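**Strategy**

The plan cuts the C6–C1' bond and the C1–O bond of the benzene ring together, back to 3,5-dimethoxybenzyne. It exploits the contiguous array C6 (chain), C1 (OH), C2 (OMe) on that single ring: the C2 methoxy sends a Grignard carbon to C6 and leaves magnesium on C1. In one flask an ortho-iodoaryl sulfonate releases the aryne, heneicosylmagnesium bromide adds, and a boronate marks C1 for oxidation. The precursor is 2-iodo-3,5-dimethoxyphenol as its 4-chlorobenzenesulfonate, preferred to the triflate because its magnesiated form should persist at −78 °C, so the aryne appears only when the long-chain Grignard is the nucleophile in excess.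

Key step: step 5

Remark on the chemistry: ring positions are numbered as in the target for all arenes (C1 OH, C2 and C4 OMe, C6 chain, C1' first chain carbon); the aryl sulfonate is only a leaving group and leaves no atom in the product.

**Route**

Step 1
Reactants: 1 3,5-dimethoxyphenol
Product: 2 2-iodo-3,5-dimethoxyphenol
Conditions: NIS (1.0 equiv), CH2Cl2, −78 °C → 0 °C, dark
Reagents that add atoms: N-iodosuccinimide, O=C1CCC(=O)N1I
Why: Electrophilic aromatic iodination of a very electron-rich ring, in which the two equivalent positions ortho to the hydroxyl outnumber the single para position, hydrogen bonding of the phenol to the succinimide carbonyl in a non-polar solvent should deliver iodine ortho, one equivalent of reagent limits di-iodination, and the isomers should separate on silica.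

Step 2
Reactants: 2 2-iodo-3,5-dimethoxyphenol
Product: 3 2-iodo-3,5-dimethoxyphenyl 4-chlorobenzenesulfonate
Conditions: 4-ClC6H4SO2Cl, Et3N, DMAP (cat.), CH2Cl2, 0 °C → rt
Reagents that add atoms: 4-chlorobenzenesulfonyl chloride, O=S(=O)(Cl)c1ccc(Cl)cc1
Why: DMAP-catalysed O-sulfonylation of a phenol, which the ortho iodine slows but should not block, with no other nucleophilic site in the molecule.

Step 3
Reactants: 4 heneicosan-1-ol
Product: 5 1-bromoheneicosane
Conditions: CBr4, PPh3, CH2Cl2, 0 °C → rt
Reagents that add atoms: carbon tetrabromide, BrC(Br)(Br)Br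
Why: Appel reaction, in which the alkoxyphosphonium ion is displaced by bromide in an SN2 step at an unhindered primary carbon with no competing functional group.

Step 4
Reactants: 5 1-bromoheneicosane
Product: 6 heneicosylmagnesium bromide
Conditions: Mg turnings (I2-activated), THF, 50 °C → reflux, slow addition of 5; solution kept at about 30 °C and titrated
Reagents that add atoms: magnesium, [Mg]
Why: Grignard formation by insertion of magnesium into a primary C–Br bond, where slow addition in warm THF should limit Wurtz coupling and keep the waxy reagent dissolved.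

Step 5
Reactants: 3 2-iodo-3,5-dimethoxyphenyl 4-chlorobenzenesulfonate; 6 heneicosylmagnesium bromide; 7 2-isopropoxy-4,4,5,5-tetramethyl-1,3,2-dioxaborolane
Product: 11 2-(2-heneicosyl-4,6-dimethoxyphenyl)-4,4,5,5-tetramethyl-1,3,2-dioxaborolane, via 2-(chloromagnesio)-3,5-dimethoxyphenyl 4-chlorobenzenesulfonate 8 (not isolated), via 3,5-dimethoxybenzyne 9 (not isolated), via (2-heneicosyl-4,6-dimethoxyphenyl)magnesium bromide 10 (not isolated)
Conditions: iPrMgCl·LiCl (1.0 equiv), THF, −78 °C; cannulated slowly into 6 (2 equiv), THF, 25–30 °C; then 7 (4 equiv), 0 °C → rt; aq. NH4Cl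
Reagents that add atoms: none
Why: Iodine–magnesium exchange at −78 °C turns 3 into arylmagnesium 8, which should survive at that temperature and, on meeting the warm solution of 6, lose chloromagnesium 4-chlorobenzenesulfonate by β-elimination to give aryne 9 with its triple bond between C1 and C6. The C2 methoxy group polarises the strained triple bond by induction, so C6 is the more electrophilic terminus; the primary alkyl Grignard bonds there (new C6–C1' bond) and magnesium arrives on C1, chelated by the neighbouring methoxy oxygen, as 10. Boronate 7 then captures 10 through an ate complex that expels isopropoxide, forming the C1–B bond. The closest known reaction type is carbomagnesiation of arynes released from 2-magnesiated aryl sulfonates followed by electrophilic quench, joined to the standard borylation of aryl Grignard reagents by isopropoxy pinacolborane. No ring closes and no stereocenter forms. The step needs regioselective addition across C1–C6, secured by the C2 methoxy next to C1 (the C4 methoxy, meta to C6, exerts only a weak opposing pull), and it needs to avoid isopropyl transfer, secured by consuming exactly one equivalent of iPrMgCl·LiCl before the aryne is set free in an excess of 6.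

Step 6
Reactants: 11 2-(2-heneicosyl-4,6-dimethoxyphenyl)-4,4,5,5-tetramethyl-1,3,2-dioxaborolane
Product: 12 6-n-heneicosyl-2,4-dimethoxyphenol
Conditions: 30% aq. H2O2, aq. NaOH, degassed THF, 0 °C → rt; aq. Na2S2O3, aq. NH4Cl
Reagents that add atoms: hydrogen peroxide, OO
Why: Oxidative ipso-hydroxylation of an arylboronic ester, in which hydroperoxide adds to boron, the aryl group migrates from boron to oxygen at C1 and the borate is hydrolysed, while the ethers and the chain are inert and cold, air-free conditions with a reductive quench protect the electron-rich phenol.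

**Compound list**

1 | 3,5-dimethoxyphenol | COc1cc(O)cc(OC)c1 | starting material
2 | 2-iodo-3,5-dimethoxyphenol | COc1cc(O)c(I)c(OC)c1 | intermediate
3 | 2-iodo-3,5-dimethoxyphenyl 4-chlorobenzenesulfonate | COc1cc(OC)c(I)c(OS(=O)(=O)c2ccc(Cl)cc2)c1 | intermediate
4 | heneicosan-1-ol | CCCCCCCCCCCCCCCCCCCCCO | starting material
5 | 1-bromoheneicosane | CCCCCCCCCCCCCCCCCCCCCBr | intermediate
6 | heneicosylmagnesium bromide | CCCCCCCCCCCCCCCCCCCCC[Mg]Br | intermediate
7 | 2-isopropoxy-4,4,5,5-tetramethyl-1,3,2-dioxaborolane | CC(C)OB1OC(C)(C)C(C)(C)O1 | starting material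
8 | 2-(chloromagnesio)-3,5-dimethoxyphenyl 4-chlorobenzenesulfonate | COc1cc(OC)c([Mg]Cl)c(OS(=O)(=O)c2ccc(Cl)cc2)c1 | intermediate
9 | 3,5-dimethoxybenzyne (1,2-didehydro-3,5-dimethoxybenzene) | COC1=CC(OC)=CC#C1 | intermediate
10 | (2-heneicosyl-4,6-dimethoxyphenyl)magnesium bromide | CCCCCCCCCCCCCCCCCCCCCc1cc(OC)cc(OC)c1[Mg]Br | intermediate
11 | 2-(2-heneicosyl-4,6-dimethoxyphenyl)-4,4,5,5-tetramethyl-1,3,2-dioxaborolane | CCCCCCCCCCCCCCCCCCCCCc1cc(OC)cc(OC)c1B2OC(C)(C)C(C)(C)O2 | intermediate
12 | 6-n-heneicosyl-2,4-dimethoxyphenol | CCCCCCCCCCCCCCCCCCCCCc1cc(OC)cc(OC)c1O | target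

**Step count**

Total steps: 6. Longest linear sequence: 4 steps (steps 1, 2, 5, 6 from 1; equally steps 3, 4, 5, 6 from 4).

**Steps most likely to fail**

Step 5. The aryne may be consumed unselectively, by self-oligomerisation, by attack of adduct 10 on a second aryne or by isopropyl transfer. The hindered C1–Mg bond may also be protonated before boron capture. The fallback installs the chain and the boron in separate operations and sets out from 1 and 6. Phenol 1 would be triflated (Tf2O, pyridine, CH2Cl2) to 3,5-dimethoxyphenyl trifluoromethanesulfonate F1. This would be coupled with 6 under Fe(acac)3 catalysis (Kumada-type coupling, THF/NMP, 0 °C) to give 1-heneicosyl-3,5-dimethoxybenzene F2. NBS in MeCN should brominate the position between the chain and a methoxy group, which is ortho to one methoxy and para to the other, giving 2-bromo-1-heneicosyl-3,5-dimethoxybenzene F3. Bromine–lithium exchange (nBuLi, THF, −78 °C → −40 °C) would give (2-heneicosyl-4,6-dimethoxyphenyl)lithium F4, and quench with 7 comes back to the route at 11.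

Step 1. Regiocontrol between the ortho and para positions of the phenol may be poor, and over-iodination may occur. The fallback uses directed ortho-metalation and sets out from 1. Carbamoylation (ClCONEt2, K2CO3, MeCN, reflux) would give 3,5-dimethoxyphenyl N,N-diethylcarbamate F5. Lithiation with sBuLi/TMEDA (THF, −78 °C) should occur between the carbamate and a methoxy group to give 2-lithio-3,5-dimethoxyphenyl N,N-diethylcarbamate F6. Iodine quench would give 2-iodo-3,5-dimethoxyphenyl N,N-diethylcarbamate F7, and hydrolysis (NaOH, EtOH/H2O, reflux) comes back to the route at 2.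

Step 4. Wurtz homocoupling may compete, and insertion may stall because the long-chain halide and its Grignard reagent are poorly soluble. The fallback reaches the organomagnesium through the organolithium and sets out from 5. Finkelstein exchange (NaI, acetone, reflux) would give 1-iodoheneicosane F8. Iodine–lithium exchange with tBuLi (2.1 equiv, pentane/Et2O, −78 °C, dilute) would give heneicosyllithium F9, and transmetalation with MgBr2·OEt2 comes back to the route at 6.

**Further compounds**

F1 | step 5 | 3,5-dimethoxyphenyl trifluoromethanesulfonate | COc1cc(OC)cc(OS(=O)(=O)C(F)(F)F)c1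
F2 | step 5 | 1-heneicosyl-3,5-dimethoxybenzene | CCCCCCCCCCCCCCCCCCCCCc1cc(OC)cc(OC)c1
F3 | step 5 | 2-bromo-1-heneicosyl-3,5-dimethoxybenzene | CCCCCCCCCCCCCCCCCCCCCc1cc(OC)cc(OC)c1Br
F4 | step 5 | (2-heneicosyl-4,6-dimethoxyphenyl)lithium | CCCCCCCCCCCCCCCCCCCCCc1cc(OC)cc(OC)c1[Li]
F5 | step 1 | 3,5-dimethoxyphenyl N,N-diethylcarbamate | CCN(CC)C(=O)Oc1cc(OC)cc(OC)c1
F6 | step 1 | 2-lithio-3,5-dimethoxyphenyl N,N-diethylcarbamate | CCN(CC)C(=O)Oc1cc(OC)cc(OC)c1[Li]
F7 | step 1 | 2-iodo-3,5-dimethoxyphenyl N,N-diethylcarbamate | CCN(CC)C(=O)Oc1cc(OC)cc(OC)c1I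
F8 | step 4 | 1-iodoheneicosane | CCCCCCCCCCCCCCCCCCCCCI
F9 | step 4 | heneicosyllithium | [Li]CCCCCCCCCCCCCCCCCCCCC
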